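Read shares, not concentrations.

| flask | substrate | partner | catalyst | time |
|---|---|---|---|---|
| blue | 250 mM | 500 mM | 25.0 mM |  |
| ochre | 150 mM | 400 mM | 25.0 mM |  |
| teal | 250 mM | 500 mM | 50.0 mM |  |
| green | 120 mM | 500 mM | 25.0 mM |  |
| grey | 72.0 mM | 500 mM | 25.0 mM | 84 min |

| run | time / min | [target] / mM |
|---|---|---|
| blue run | 10 | 6.7 |
| blue run | 21 | 18.8 |
| blue run | 32 | 31.0 |
| blue run | 42 | 46.8 |
| blue run | 52 | 62.5 |
| blue run | 63 | 78.0 |
| blue run | 74 | 92.1 |
| blue run | 84 | 97.3 |
| ochre run | 10 | 4.7 |
| ochre run | 21 | 12.9 |
| ochre run | 32 | 20.5 |
| ochre run | 42 | 29.1 |
| ochre run | 52 | 38.9 |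
| ochre run | 63 | 48.5 |
| ochre run | 74 | 58.6 |
| ochre run | 84 | 67.8 |
| teal run | 10 | 11.5 |
| teal run | 21 | 35.6 |
| teal run | 32 | 62.5 |
| teal run | 42 | 88.6 |
| teal run | 52 | 111.7 |
| teal run | 63 | 132.5 |
| teal run | 74 | 139.7 |
| teal run | 84 | 138.2 |
| green run | 10 | 3.8 |
| green run | 21 | 9.0 |
| green run | 32 | 13.9 |
| green run | 42 | 21.2 |
| green run | 52 | 30.2 |
| green run | 63 | 38.4 |
| green run | 74 | 46.7 |
| green run | 84 | 52.7 |

(readings scatter by 0.8 mM)

- the power of [partner] that the first rate follows, about the charge of the blue run; measure it at two percent of substrate made into target
- the power of [substrate] that the first rate follows, about the charge of the blue run; measure it at two percent of substrate made into target (one fixed amount of target, the same in the runs compared)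
- target in the grey run at 84 min, as a share of the substrate charged

- Overall: substrate + partner -> target, with catalyst as catalyst.
- Constant volume, constant temperature.
- A reading of a species includes what of it is bound.
- An order is taken over about fifteen percent of the charge, up and down.

Blue and green differ in substrate charge, so I divide c(target) by that charge. At 52 min blue stands at 25.0 % and green at 25.2 %, about the same share, so up to there the curve of share against time does not follow the charge. But at 84 min blue's share, 38.9 %, is lower than green's, with c(target) at 97.3 mM in blue and 52.7 mM in green.

Grey has the partner and catalyst of green and a smaller substrate charge, so green is its neighbour. I carry the end share, the target at 84 min as a share of the substrate charged, which in green is 43.9 %, and I reckon only the correction for grey.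

The one sign of a correction is a bend in green. Its share gains 6.92 % from 63 min to 74 min, but 5.00 % from there to 84 min. The difference between those gains is 1.92 %, while the scatter alone gives such a difference a standard deviation of 1.63 %. So I cannot read a correction from it, and I commit to the end share for grey unchanged.

The forecast differs: it gives −0.3 for ord_R, 0.8 for ord_S and 46 % for grey, holding that “Grey, with little target, should convert slightly more than green's 44%, about 46%”.

The flask gives −0.20 for ord_R, 0.68 for ord_S and 44.2 % for grey.

    catalyst + substrate → catalyst-substrate complex (0.7020 M⁻¹ min⁻¹)
    catalyst-substrate complex + partner → target + catalyst (14.16 M⁻¹ min⁻¹)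
    catalyst + partner ⇌ idle catalyst-reagent complex, settled at all times (19.50 M⁻¹)
    2 partner → lost reagent (0.1524 M⁻¹ min⁻¹)

Grey's 44.2 % stands 0.30 percentage points above the end share. In grey, partner went to lost reagent from the start, with a first half-life by this step alone of 6.56 min, while 90.7 % of the catalyst sat at the start as idle catalyst-reagent complex, the resting state. As c(partner) fell, that complex released catalyst, which took up substrate as catalyst-substrate complex, and this met partner to give target. Ochre, with substrate at 150 mM and partner at 400 mM, reads 45.2 % at 84 min, a reading 1.3 points above the end share.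

The numbers in the tables are simulated from invented constants, noise included.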